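**Assumptions.** Moracin Q has no stereocentre (C20H20O6, achiral), so no step needs stereocontrol. Compound 1 is treated as a catalogue item. It is also available in one step from 5-bromovanillin (AlCl3/pyridine).

## Retrosynthetic overview
1. Moracin Q comes from its tri-O-benzyl ether by global hydrogenolysis, which leaves the 5-OMe untouched.
2. The C4–CH2 bond comes from Pd-catalysed α-arylation of 3-methylbutan-2-one (methyl side) with a 4-bromobenzofuran.
3. The furan is the only ring formed, by tandem Sonogashira/5-endo-dig cyclisation of a 3-bromo-2-iodophenol with 3,5-bis(benzyloxy)phenylacetylene, where I reacts before Br.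
4. The iodophenol comes from 3-bromo-4,5-dihydroxybenzaldehyde by 4-O-methylation, 5-O-benzylation, Baeyer–Villiger (CHO to OH) and iodination para to OBn.
5. Both benzene rings are purchased, and the alkyne comes from 3,5-bis(benzyloxy)benzaldehyde by Ohira–Bestmann homologation.

## Forward route

**Step 1**
Reactants: 1, 3-bromo-4,5-dihydroxybenzaldehyde
Product: 2, 3-bromo-5-hydroxy-4-methoxybenzaldehyde
Conditions: DBU (1.1 equiv), MeI (1.2 equiv), DMF, 0 °C to rt
Reagents that add atoms: iodomethane, CI
Why: This is a regioselective Williamson etherification. The 4-OH (para to CHO, ortho to Br) is the most acidic, so only it is ionised by one equivalent of base and methylated.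

**Step 2**
Reactants: 2
Product: 3, 3-(benzyloxy)-5-bromo-4-methoxybenzaldehyde
Conditions: BnBr, K2CO3, DMF, rt
Reagents that add atoms: benzyl bromide, BrCc1ccccc1
Why: Williamson benzylation of the only remaining phenol gives a group that survives base and Pd and leaves together with the other two benzyls at the end.

**Step 3**
Reactants: 3
Product: 4, 3-(benzyloxy)-5-bromo-4-methoxyphenol
Conditions: mCPBA, NaHCO3, CH2Cl2, 0 °C to rt; then K2CO3, MeOH, rt
Reagents that add atoms: mCPBA, OOC(=O)c1cccc(Cl)c1 (supplies the phenolic O)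
Why: In this Baeyer–Villiger oxidation the electron-rich p-alkoxyaryl group migrates to give the aryl formate, which methanolysis cleaves to the phenol. ArBr and OBn are inert.

**Step 4**
Reactants: 4
Product: 5, 5-(benzyloxy)-3-bromo-2-iodo-4-methoxyphenol
Conditions: NIS (1.0 equiv), TsOH·H2O (10 mol %), MeCN, −20 to 0 °C, dark
Reagents that add atoms: N-iodosuccinimide, O=C1CCC(=O)N1I
Why: Electrophilic aromatic iodination goes ortho to OH and para to OBn rather than between the two oxygens. This follows the usual pattern for resorcinol ethers and the precedent of 5-bromovanillin giving 5,6-dibromovanillin.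

**Step 5**
Reactants: 6, 3,5-bis(benzyloxy)benzaldehyde
Product: 7, 1,3-bis(benzyloxy)-5-ethynylbenzene
Conditions: Ohira–Bestmann reagent, K2CO3, MeOH/THF, rt
Reagents that add atoms: dimethyl (1-diazo-2-oxopropyl)phosphonate, CC(=O)C(=[N+]=[N-])P(=O)(OC)OC (supplies the terminal alkyne carbon)
Why: Seyferth–Gilbert (Ohira–Bestmann) homologation works cleanly on a non-enolisable aryl aldehyde under mild base.

**Step 6**
Reactants: 5 and 7
Product: 8, 6-(benzyloxy)-2-[3,5-bis(benzyloxy)phenyl]-4-bromo-5-methoxy-1-benzofuran
Conditions: PdCl2(PPh3)2 (5 mol %), CuI (10 mol %), Et3N, DMF, degassed, rt to 70 °C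
Reagents that add atoms: none beyond reactant 7, C#Cc1cc(OCc2ccccc2)cc(OCc2ccccc2)c1
Why: Sonogashira coupling occurs selectively at C–I over the hindered, electron-rich C–Br. The ortho-phenol then closes the furan in situ by 5-endo-dig hydroalkoxylation.

**Step 7**
Reactants: 8 and 9, 3-methylbutan-2-one (5 equiv)
Product: 10, 1-{6-(benzyloxy)-2-[3,5-bis(benzyloxy)phenyl]-5-methoxy-1-benzofuran-4-yl}-3-methylbutan-2-one
Conditions: Pd2(dba)3 (2.5 mol %), XPhos (10 mol %), NaOtBu (2 equiv), toluene, 80 °C
Reagents that add atoms: 3-methylbutan-2-one (9), CC(=O)C(C)C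
Why: Buchwald–Hartwig ketone α-arylation takes place at the less hindered methyl terminus. The hindered aryl group, the excess ketone and deprotonation of the product suppress diarylation.

**Step 8**
Reactants: 10
Product: 11, moracin Q, 1-[2-(3,5-dihydroxyphenyl)-6-hydroxy-5-methoxy-1-benzofuran-4-yl]-3-methylbutan-2-one
Conditions: H2 (1 atm), 10 % Pd/C, EtOAc/MeOH, rt, stopped at 3 equiv uptake
Reagents that add atoms: none
Why: Catalytic hydrogenolysis removes the three benzyl ethers. The methyl ether, the non-conjugated ketone and the aromatic 2-arylbenzofuran are not reduced at 1 atm.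

## Compound list
| No. | Name | SMILES | Role |
|---|---|---|---|
| 1 | 3-bromo-4,5-dihydroxybenzaldehyde | O=Cc1cc(O)c(O)c(Br)c1 | starting material |
| 2 | 3-bromo-5-hydroxy-4-methoxybenzaldehyde | O=Cc1cc(O)c(OC)c(Br)c1 | intermediate |
| 3 | 3-(benzyloxy)-5-bromo-4-methoxybenzaldehyde | O=Cc1cc(OCc2ccccc2)c(OC)c(Br)c1 | intermediate |
| 4 | 3-(benzyloxy)-5-bromo-4-methoxyphenol | Oc1cc(OCc2ccccc2)c(OC)c(Br)c1 | intermediate |
| 5 | 5-(benzyloxy)-3-bromo-2-iodo-4-methoxyphenol | Oc1cc(OCc2ccccc2)c(OC)c(Br)c1I | intermediate |
| 6 | 3,5-bis(benzyloxy)benzaldehyde | O=Cc1cc(OCc2ccccc2)cc(OCc2ccccc2)c1 | starting material |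
| 7 | 1,3-bis(benzyloxy)-5-ethynylbenzene | C#Cc1cc(OCc2ccccc2)cc(OCc2ccccc2)c1 | intermediate |
| 8 | 6-(benzyloxy)-2-[3,5-bis(benzyloxy)phenyl]-4-bromo-5-methoxybenzofuran | COc1c(OCc2ccccc2)cc2oc(-c3cc(OCc4ccccc4)cc(OCc4ccccc4)c3)cc2c1Br | intermediate |
| 9 | 3-methylbutan-2-one | CC(=O)C(C)C | starting material |
| 10 | tri-O-benzyl moracin Q | COc1c(OCc2ccccc2)cc2oc(-c3cc(OCc4ccccc4)cc(OCc4ccccc4)c3)cc2c1CC(=O)C(C)C | intermediate |
| 11 | moracin Q (achiral) | COc1c(O)cc2oc(-c3cc(O)cc(O)c3)cc2c1CC(=O)C(C)C | target |

## Summary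
Total steps: 8.
Longest linear sequence: 7 (steps 1–4, then 6–8).

**Steps most likely to fail**
1. **Step 4, iodination regiochemistry (C3a site versus the site between the two oxygens).** Fallback: drop the C4 bromide and install the side chain from O5.
   - Carry a 5-O-(1,1-dimethylallyl) ether from 3,4-dihydroxybenzaldehyde, where iodination of the unhindered phenol is unambiguous, and build the benzofuran.
   - An aromatic Claisen rearrangement then places prenyl only at C4, because C6 is blocked.
   - O-methylation, then hydroboration and oxidation, gives the ketone.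
2. **Step 7, α-arylation of a hindered, electron-rich bromide (hydrodebromination or no reaction).** Fallback: make the aryl group the nucleophile. Br/Li exchange (n-BuLi, −78 °C) and BF3·OEt2-assisted opening of 2-isopropyloxirane at CH2 gives ArCH2CH(OH)iPr, which Dess–Martin oxidation converts to 10.
3. **Step 8, over-reduction of the furan C2=C3 bond during hydrogenolysis.** Fallback: change the protecting-group plan to MOM ethers. This uses MOMCl in step 2 and 3,5-bis(methoxymethoxy)benzaldehyde in step 5, and finishes with non-reductive HCl/MeOH cleavage.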